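The target comes out of the substrate by two paths, one catalysed by acid and one without it, while a third exit leads reversibly to the dormant form.

    substrate + acid → weak acid + acid + target (k1 = 0.612 M⁻¹ s⁻¹)
    weak acid ⇌ conjugate base + acid, settled at all times (K2 = 5.0 × 10⁻⁶ M)
    substrate → weak acid + target (k3 = 0.00566 s⁻¹)
    crystals ⇌ weak acid, rate k4*(cs4 - [weak acid]) while solid is left; crystals form when [weak acid] > cs4 (cs4 = 4.7 mM, k4 = 0.193 s⁻¹)
    target ⇌ isomer of the product (K5 = 0.48, k5 = 0.00342 s⁻¹)
    substrate ⇌ dormant form (K6 = 8.9, k6 = 0.0162 s⁻¹)
substrate 0.20 M; acid 0.0200 M; time 2.0 min
- part of the substrate that has reacted at 2.0 min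
- pH of the solution at 2.0 min
- acid is the free proton; pH is minus the decimal logarithm of its molar concentration
- what is said of weak acid includes crystals
- crystals is a solid; its amount is given per volume of the solution
- what has gone from substrate into another species counts as reacted, even if it can come back
- run time (flask): 2.0 min

I worked with the fraction of substrate left, since c is its complement once the dormant form counts as reacted. The acid comes back in the catalysed step, and even a whole charge dissolved as weak acid would give a conjugate base of 0.0500 mM, far less than 0.0200 M. So I held c(acid) and the pH at their charged level and took the catalysed step as pseudo-first-order. The isomer of the product and the crystals lie downstream, in none of the substrate's rate terms.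

That left two coupled pools, substrate and dormant form, with an irreversible drain 0.0179 s⁻¹, a forward rate constant 0.0162 s⁻¹ and a return 0.00182 s⁻¹. Their eigenvalues are a fast 0.0350 s⁻¹ and a slow 9.31 × 10⁻⁴ s⁻¹. The fraction left is a sum of two exponentials, and I carried the weight of the slower one, 2.61%, the tail share: the part of the charge that decays at the slow rate.

At 2.0 min the slow term was 2.33% and the fast term 1.46%, so 3.80% was left and c was 96.2%. Turning the time, I expected a later reading to gain at most the 3.80% still left, and slowly, since the slow term already led. Turning the acid, I expected a diluted effect, since the catalysed term is about a third of the fast eigenvalue. Turning the substrate charge, I expected nothing, since each substrate term is linear in c(substrate) at held acid and the charge cancels from the fraction left.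

The forecast, citing “the slow return from the dormant form setting the small remainder”, gave 96.2% and pH 1.7.

The flask gave 96.2% and pH 1.70, with 3.8% of the substrate left, and the settings ranked time (2.5 points), then acid (1 points), then substrate (under 0.05 points). For the neighbour flask, read at 50 s, the same two terms gave 19.4% left, and it held 19%. The flask was not at rest at 2.0 min. For 20.0 min the slow term gave 0.854%. At 20.0 min the substrate stood at 0.854%, and at 20.0 min c had reached 99.1%. Between 2.00 min and 20.0 min the target rose from 43.9% to 57.0%, the isomer of the product rose from 10.5% to 26.6%, and the dormant form fell from 41.8% to 15.6%.

The numbers are made up; the rest is arithmetic.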